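The earlier runs and the new flask are simulated with made-up constants; noise was put on by code.

The beta run was where I began when you asked for a quick number on the gamma flask and suspected a small floor under the target.

| flask | substrate | first nucleophile | second nucleophile | remark | time |
|---|---|---|---|---|---|
| gamma | 0.66 M | 0.60 equiv | 3 equiv | the very flask that is asked about, followed so far |  |
| beta | 0.66 M | 0.40 equiv | 3 equiv | run made earlier |  |
| flask | 0.66 M | 0.600 equiv | 3.00 equiv |  | 6.0 d |

| run | time / d | target / % | other capture product / % |
|---|---|---|---|
| gamma | 0.125 | 37.6 | 42.3 |
| gamma | 0.333 | 35.9 | 49.9 |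
| gamma | 0.625 | 28.6 | 49.7 |
| gamma | 1.04 | 20.9 | 49.6 |
| gamma | 1.67 | 12.7 | 50.0 |
| gamma | 2.08 | 9.7 | 49.6 |
| gamma | 2.50 | 7.7 | 49.5 |
| beta | 0.625 | 20.7 | 60.3 |
| beta | 1.25 | 12.7 | 60.2 |
| beta | 1.67 | 10.0 | 60.1 |
| beta | 2.50 | 5.7 | 60.2 |
| beta | 3.00 | 4.2 | 60.0 |
| beta | 4.00 | 2.1 | 60.0 |

(scatter of a reading: 0.3 percentage points)

* ratio of target to other capture product at 6.0 min
* ratio of target to other capture product at 3.0 h
* ratio of target to other capture product at 6.0 d
* which of target and other capture product there is more of at 6.0 d

In the gamma run the other capture product stayed level near 49.5% while the target kept falling. I therefore treated the late target as a first-order lag relaxing through a reversible step into some unseen species, with target plus that species forming a fixed stock: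

rate of change of target = −k_f·target + k_b·(stock − target)

target(t) = floor + (target(s) − floor)·exp(−rate·(t − s)), with rate = k_f + k_b

I took the rate from the two early beta readings, ignoring the floor there, which gave 0.782 d⁻¹. The gamma run then gave the floor from its readings at 1.67 d and 2.50 d, and the stock from its reading at 0.625 d carried back to zero time:

floor = 2.22%

stock = 45.2%

floor share = 4.92%

This floor share, the equilibrium fraction of the stock that remains target, was a rough reading: the beta tail, reckoned the same way, put its floor at 0.575%. I committed to 2.58% of target at 6.0 d, a ratio of 0.0521.

The forecast gave 1.43, 0.89 and 0.02, with other capture product leading, and noted: “The late slopes flatten slightly, which may indicate a small floor”. I had nothing better for the two early times, but at 6.0 d my ratio stood at 0.0521 against the forecast's 0.02.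

The flask gave 1.46, 0.903 and 0.0482, with other capture product leading.

    substrate → intermediate (k = 0.701 h⁻¹)
    first nucleophile + intermediate → target (k = 56.2 L mol⁻¹ h⁻¹)
    second nucleophile + intermediate → other capture product (k = 7.51 L mol⁻¹ h⁻¹)
    intermediate → solvolysis product (k = 1.62 h⁻¹)
    target ⇌ isomer of the product (K = 20.2, k = 0.0332 h⁻¹)

In this flask the half-life of target by the forward step to the isomer of the product alone was 0.87 d, short against the 6.0 d, and at 6.00 d 2.39% of target stood beside 42.1% of the isomer of the product, with 2.10% of target at 60.0 d. The floor share applied to the sum of those two at 6.00 d gave a floor of 2.19% in this flask, and applied to the same sum of 29.8% in the neighbour with 0.360 equiv of first nucleophile it gave 1.46%, where that neighbour held 1.60% of target at 6.00 d.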